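The pyrrolidinone ring of the target (N1–C2(=O)–C3–C4–C5) is traced back to a six-membered 3-diazopiperidine-2,4-dione carrying the fully substituted benzyl group on nitrogen. A Wolff rearrangement expels nitrogen, shifts the ketone-side methylene onto the diazo carbon and thereby forges the C3–C4 bond of the lactam while shrinking the ring by one atom; the extruded carbonyl carbon ends up as a C3 carboxyl group that is lost on heating. The feature exploited is that C3 of the γ-lactam is an unsubstituted methylene flanked by the C2 carbonyl, so a traceless carboxyl can sit there. The precursor is assembled from a tribromoveratryl bromide and 3-diazopiperidine-2,4-dione; boron tribromide unmasks the catechol last.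

Key step: step 6

Assumption: the target has no stereogenic element (every sp3 carbon is a CH2 group), so the single stereoisomer asked for is the achiral compound itself and no step needs stereocontrol.

Step 1
Reactants: 1 4-methylbenzene-1,2-diol (4-methylcatechol)
Product: 2 3,4,6-tribromo-5-methylbenzene-1,2-diol
Conditions: Br2 (3.1 equiv), AcOH, 10 °C → rt, dark
Reagents that add atoms: bromine, BrBr
Why: Electrophilic aromatic bromination, in which each of the three free ring positions lies ortho or para to a hydroxyl group, so the catechol should take up exactly three bromine atoms, while metered bromine, low temperature and darkness keep oxidation to the o-quinone and side-chain attack in check.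

Step 2
Reactants: 2 3,4,6-tribromo-5-methylbenzene-1,2-diol
Product: 3 1,2,4-tribromo-5,6-dimethoxy-3-methylbenzene (2,3,6-tribromo-4,5-dimethoxytoluene)
Conditions: MeI (3 equiv), K2CO3, DMF, rt, N2
Reagents that add atoms: iodomethane, CI
Why: Williamson ether synthesis on two acidic, bromine-flanked phenols with a small methyl electrophile, giving methyl ethers that tolerate the radical bromination, hydride base, light and heat of the later steps.

Step 3
Reactants: 3 1,2,4-tribromo-5,6-dimethoxy-3-methylbenzene
Product: 4 1,2,4-tribromo-3-(bromomethyl)-5,6-dimethoxybenzene (2,3,6-tribromo-4,5-dimethoxybenzyl bromide)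
Conditions: NBS (1.05 equiv), AIBN (cat.), PhCF3, 85 °C
Reagents that add atoms: N-bromosuccinimide, O=C1CCC(=O)N1Br
Why: Wohl–Ziegler benzylic bromination, which should be clean because the ring bears no hydrogen and the aryl methyl C–H bonds are far more easily abstracted than those of the methoxy groups, a near-stoichiometric charge of NBS limiting dibromination.

Step 4
Reactants: 5 piperidine-2,4-dione
Product: 6 3-diazopiperidine-2,4-dione
Conditions: 4-acetamidobenzenesulfonyl azide (1.1 equiv), Et3N, MeCN, 0 °C → rt
Reagents that add atoms: 4-acetamidobenzenesulfonyl azide, CC(=O)Nc1ccc(cc1)S(=O)(=O)N=[N+]=[N-]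
Why: Regitz diazo transfer to the C3 methylene flanked by the ketone and lactam carbonyls, whose enolate attacks the terminal azide nitrogen and collapses to the diazo compound and the sulfonamide, and which at the same time blocks the most acidic carbon against alkylation in step 5.

Step 5
Reactants: 6 3-diazopiperidine-2,4-dione; 4 1,2,4-tribromo-3-(bromomethyl)-5,6-dimethoxybenzene
Product: 7 3-diazo-1-(2,3,6-tribromo-4,5-dimethoxybenzyl)piperidine-2,4-dione
Conditions: NaH (1.05 equiv), DMF, 0 °C; then 4, 0 °C → rt
Reagents that add atoms: none
Why: N-alkylation of a lactam anion by SN2 displacement at a primary benzylic bromide, which should succeed because with C3 blocked the N–H is the most acidic site left, the diazo group tolerates a non-nucleophilic hydride base, and the sodium amide anion in DMF reacts preferentially at nitrogen.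

Step 6
Reactants: 7 3-diazo-1-(2,3,6-tribromo-4,5-dimethoxybenzyl)piperidine-2,4-dione
Product: 9 2-oxo-1-(2,3,6-tribromo-4,5-dimethoxybenzyl)pyrrolidine-3-carboxylic acid (racemic), via exocyclic ketene 8 (not isolated)
Conditions: hν (365 nm LED), MeCN–H2O (4:1), rt, degassed
Reagents that add atoms: water, O
Why: This is a photochemical Wolff rearrangement of a cyclic 2-diazo-1,3-dicarbonyl compound, the standard ring contraction of that class: excitation of the diazo chromophore expels N2 and, because the ring holds the diazo group s-cis to both carbonyls, the C5 methylene shifts from the C4 ketone carbon to C3 in concert or through a short-lived acylcarbene, giving ketene 8, to which water adds. The five-membered lactam is thus closed by a 1,2-alkyl shift (six- to five-membered contraction that creates the C3–C4 bond of the pyrrolidinone) and not by an end-to-end cyclisation, so no Baldwin-type mode applies. The C3 stereocentre arises by unselective protonation of the enol of the ketene hydrate and is racemic, which is immaterial because step 7 removes it. The selectivity needed is migration of the ketone-side carbon and not of the lactam nitrogen; this is secured because the amide carbonyl, with its nitrogen lone pair tied up in resonance, is a far poorer Wolff partner than the ketone, so 2-diazo-3-oxo amides rearrange on the ketone side. Light of 365 nm should be absorbed essentially only by the diazo group, leaving the three aryl C–Br bonds (absorbing at shorter wavelength) and the methyl ethers untouched, and the large excess of water should outrun ketene dimerisation.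

Step 7
Reactants: 9 2-oxo-1-(2,3,6-tribromo-4,5-dimethoxybenzyl)pyrrolidine-3-carboxylic acid
Product: 10 1-(2,3,6-tribromo-4,5-dimethoxybenzyl)pyrrolidin-2-one
Conditions: DMSO, 140 °C
Reagents that add atoms: none
Why: Thermal decarboxylation of a malonic half-amide through a six-membered hydrogen-bonded transition state to the lactam enol, which tautomerises to 10 and erases the C3 stereocentre, while ethers, aryl bromides and the lactam are inert at this temperature.

Step 8
Reactants: 10 1-(2,3,6-tribromo-4,5-dimethoxybenzyl)pyrrolidin-2-one
Product: 11 1-(2,3,6-tribromo-4,5-dihydroxybenzyl)pyrrolidin-2-one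
Conditions: BBr3 (5 equiv), CH2Cl2, −78 °C → rt; then ice-water, N2
Reagents that add atoms: none
Why: Boron tribromide cleavage of aryl methyl ethers, in which boron complexes each ortho-flanked methoxy oxygen and bromide attacks the methyl carbon, while the tertiary lactam only binds the Lewis acid reversibly (hence the excess), the aryl C–Br bonds are inert, and an acidic, oxygen-free work-up should avoid quinone or quinone-methide formation.

Compound list
1 | 4-methylbenzene-1,2-diol (4-methylcatechol) | Cc1ccc(O)c(O)c1 | starting material
2 | 3,4,6-tribromo-5-methylbenzene-1,2-diol | Cc1c(Br)c(O)c(O)c(Br)c1Br | intermediate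
3 | 1,2,4-tribromo-5,6-dimethoxy-3-methylbenzene | Cc1c(Br)c(OC)c(OC)c(Br)c1Br | intermediate
4 | 1,2,4-tribromo-3-(bromomethyl)-5,6-dimethoxybenzene | BrCc1c(Br)c(OC)c(OC)c(Br)c1Br | intermediate
5 | piperidine-2,4-dione | O=C1CC(=O)NCC1 | starting material
6 | 3-diazopiperidine-2,4-dione | [N-]=[N+]=C1C(=O)CCNC1=O | intermediate
7 | 3-diazo-1-(2,3,6-tribromo-4,5-dimethoxybenzyl)piperidine-2,4-dione | [N-]=[N+]=C1C(=O)CCN(Cc2c(Br)c(OC)c(OC)c(Br)c2Br)C1=O | intermediate
8 | 3-(oxomethylidene)-1-(2,3,6-tribromo-4,5-dimethoxybenzyl)pyrrolidin-2-one (ketene, not isolated) | O=C=C1CCN(Cc2c(Br)c(OC)c(OC)c(Br)c2Br)C1=O | intermediate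
9 | 2-oxo-1-(2,3,6-tribromo-4,5-dimethoxybenzyl)pyrrolidine-3-carboxylic acid (racemic) | OC(=O)C1CCN(Cc2c(Br)c(OC)c(OC)c(Br)c2Br)C1=O | intermediate
10 | 1-(2,3,6-tribromo-4,5-dimethoxybenzyl)pyrrolidin-2-one | O=C1CCCN1Cc1c(Br)c(OC)c(OC)c(Br)c1Br | intermediate
11 | 1-(2,3,6-tribromo-4,5-dihydroxybenzyl)pyrrolidin-2-one | O=C1CCCN1Cc1c(Br)c(O)c(O)c(Br)c1Br | target

Total step count: 8
Longest linear sequence: 7 steps (steps 1, 2, 3, 5, 6, 7, 8; compounds 1 → 2 → 3 → 4 → 7 → 9 → 10 → 11)

Steps most likely to fail

Step 5. The ambident lactam anion may react at oxygen, the base may deprotonate C5 next to the ketone, or displacement at the di-ortho-brominated benzylic carbon may be slow enough for the diazo compound to decompose under the basic conditions. The fallback avoids amide alkylation altogether: it sets out from 4 and comes back at 7. Bromide displacement with β-alanine ethyl ester (hydrochloride, K2CO3, MeCN, 50 °C) should give ethyl 3-[(2,3,6-tribromo-4,5-dimethoxybenzyl)amino]propanoate F1. Acylation with ethyl malonyl chloride and Et3N in CH2Cl2 should give ethyl 3-[(3-ethoxy-3-oxopropyl)(2,3,6-tribromo-4,5-dimethoxybenzyl)amino]-3-oxopropanoate F2. Dieckmann condensation (NaOEt, EtOH, reflux) should close the ring to ethyl 2,4-dioxo-1-(2,3,6-tribromo-4,5-dimethoxybenzyl)piperidine-3-carboxylate F3. Hydrolysis and decarboxylation in refluxing aqueous MeCN should give 1-(2,3,6-tribromo-4,5-dimethoxybenzyl)piperidine-2,4-dione F4. Regitz diazo transfer with 4-acetamidobenzenesulfonyl azide and Et3N then delivers 7.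

Step 6. The excited diazo compound may isomerise or insert into the O–H bond of water instead of undergoing the 1,2-shift, stray short-wavelength light may cleave aryl C–Br bonds, or the ketene may oligomerise before hydration. The fallback gives up the ring contraction and sets out from 4, coming back at 10: the sodium salt of pyrrolidin-2-one (NaH, THF–DMF, 0 °C → rt) is benzylated on nitrogen by 4, a standard lactam alkylation, and steps 6 and 7 are bypassed. This fallback makes no new compound, F0.

Step 1. Excess bromine may oxidise the electron-rich catechol to the o-quinone, whose quinone-methide tautomer leads to side-chain bromination and tars. The fallback inverts the order of events, setting out from 1 and coming back at 3. Methylation first (MeI, K2CO3, DMF) should give 1,2-dimethoxy-4-methylbenzene F5, which cannot be oxidised to a quinone. Exhaustive electrophilic bromination of the ether (excess Br2, catalytic Fe powder, CH2Cl2, rt → 40 °C) should then fill the three ring positions and give 3.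

Further compounds
F1 | step 5 | ethyl 3-[(2,3,6-tribromo-4,5-dimethoxybenzyl)amino]propanoate | CCOC(=O)CCNCc1c(Br)c(OC)c(OC)c(Br)c1Br
F2 | step 5 | ethyl 3-[(3-ethoxy-3-oxopropyl)(2,3,6-tribromo-4,5-dimethoxybenzyl)amino]-3-oxopropanoate | CCOC(=O)CC(=O)N(CCC(=O)OCC)Cc1c(Br)c(OC)c(OC)c(Br)c1Br
F3 | step 5 | ethyl 2,4-dioxo-1-(2,3,6-tribromo-4,5-dimethoxybenzyl)piperidine-3-carboxylate | CCOC(=O)C1C(=O)CCN(Cc2c(Br)c(OC)c(OC)c(Br)c2Br)C1=O
F4 | step 5 | 1-(2,3,6-tribromo-4,5-dimethoxybenzyl)piperidine-2,4-dione | O=C1CC(=O)N(Cc2c(Br)c(OC)c(OC)c(Br)c2Br)CC1
F0 | step 6 | none | none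
F5 | step 1 | 1,2-dimethoxy-4-methylbenzene | Cc1ccc(OC)c(OC)c1
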